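**Assumption:** the target has no stereocentres (it is achiral), so no enantiocontrol is needed; 4-fluoro-3,5-dimethoxybenzaldehyde (2) is taken as a catalogue building block. The route has not been run; conditions are proposed by analogy to known reaction types.

## Retrosynthetic overview

1. The target is the head-to-tail pentamer of 1,2,3,5-tetraoxybenzene; global O-demethylation of the undecamethyl ether 14 is the last step.
2. The obvious iterative Ullmann coupling of electron-rich, di-ortho-substituted aryl bromides is avoided. Each Ar–O bond is made by metal-free SNAr of a chain-end phenoxide on 2, whose para-CHO activates the flanked C–F bond.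
3. The same CHO is then converted to the next chain-end phenol by Baeyer–Villiger (Dakin-type) oxidation, so the formyl group is a traceless activator and a latent OH.
4. No ring is constructed; the five bought benzene rings are joined in the order E (3,4,5-trioxygenated end) → D → C → B → A by four identical SNAr/Dakin cycles.

## Route

**Step 1**
Reactants: 1 3,4,5-trimethoxyphenol; 2 4-fluoro-3,5-dimethoxybenzaldehyde
Product: 3 3,5-dimethoxy-4-(3,4,5-trimethoxyphenoxy)benzaldehyde
Conditions: Cs2CO3 (1.5 equiv), 2 (1.3 equiv), DMSO, 120 °C, Ar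
Reagents that add atoms: none
Why: SNAr (addition–elimination) of the unhindered caesium phenoxide on the fluoride para to CHO, where the formyl group stabilises the Meisenheimer intermediate and attack perpendicular to the ring tolerates the two ortho OMe groups.

**Step 2**
Reactants: 3 3,5-dimethoxy-4-(3,4,5-trimethoxyphenoxy)benzaldehyde
Product: 5 3,5-dimethoxy-4-(3,4,5-trimethoxyphenoxy)phenol, via dimer aryl formate 4 (not isolated)
Conditions: mCPBA (1.5 equiv), CH2Cl2, 0 °C to rt; aq Na2S2O3/NaHCO3 wash; then K2CO3 (cat.), MeOH, rt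
Reagents that add atoms: mCPBA, OOC(=O)c1cccc(Cl)c1
Why: Baeyer–Villiger (Dakin-type) oxidation in which the electron-rich para-aryloxy aryl group migrates in preference to H to give the aryl formate, which is cleaved by methanolysis.

**Step 3**
Reactants: 5 3,5-dimethoxy-4-(3,4,5-trimethoxyphenoxy)phenol; 2 4-fluoro-3,5-dimethoxybenzaldehyde
Product: 6 4-[3,5-dimethoxy-4-(3,4,5-trimethoxyphenoxy)phenoxy]-3,5-dimethoxybenzaldehyde (trimer aldehyde)
Conditions: Cs2CO3 (1.5 equiv), 2 (1.3 equiv), DMSO, 120 °C, Ar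
Reagents that add atoms: none
Why: The same SNAr as step 1; the reacting phenol is again a 3,5-dimethoxy-4-aryloxyphenol with free ortho positions, so reactivity does not depend on chain length.

**Step 4**
Reactants: 6 trimer aldehyde
Product: 8 4-[3,5-dimethoxy-4-(3,4,5-trimethoxyphenoxy)phenoxy]-3,5-dimethoxyphenol (trimer phenol), via trimer aryl formate 7 (not isolated)
Conditions: mCPBA (1.5 equiv), CH2Cl2, 0 °C to rt; aq Na2S2O3/NaHCO3 wash; then K2CO3 (cat.), MeOH, rt
Reagents that add atoms: mCPBA, OOC(=O)c1cccc(Cl)c1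
Why: Baeyer–Villiger (Dakin-type) oxidation with aryl migration followed by formate methanolysis; diaryl ethers and methyl ethers are inert to the peracid at rt.

**Step 5**
Reactants: 8 trimer phenol; 2 4-fluoro-3,5-dimethoxybenzaldehyde
Product: 9 tetramer aldehyde, 4-{4-[3,5-dimethoxy-4-(3,4,5-trimethoxyphenoxy)phenoxy]-3,5-dimethoxyphenoxy}-3,5-dimethoxybenzaldehyde
Conditions: Cs2CO3 (1.5 equiv), 2 (1.5 equiv), DMSO, 120 °C, Ar
Reagents that add atoms: none
Why: SNAr of the chain-end phenoxide on the formyl-activated fluoride, as in step 1.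

**Step 6**
Reactants: 9 tetramer aldehyde
Product: 11 tetramer phenol, 4-{4-[3,5-dimethoxy-4-(3,4,5-trimethoxyphenoxy)phenoxy]-3,5-dimethoxyphenoxy}-3,5-dimethoxyphenol, via tetramer aryl formate 10 (not isolated)
Conditions: mCPBA (1.5 equiv), CH2Cl2, 0 °C to rt; aq Na2S2O3/NaHCO3 wash; then K2CO3 (cat.), MeOH, rt
Reagents that add atoms: mCPBA, OOC(=O)c1cccc(Cl)c1
Why: Baeyer–Villiger (Dakin-type) oxidation with aryl migration, then formate methanolysis, as in step 2.

**Step 7**
Reactants: 11 tetramer phenol; 2 4-fluoro-3,5-dimethoxybenzaldehyde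
Product: 12 pentamer aldehyde, 4-(4-{4-[3,5-dimethoxy-4-(3,4,5-trimethoxyphenoxy)phenoxy]-3,5-dimethoxyphenoxy}-3,5-dimethoxyphenoxy)-3,5-dimethoxybenzaldehyde
Conditions: Cs2CO3 (1.5 equiv), 2 (1.5 equiv), DMSO, 120 °C, Ar
Reagents that add atoms: none
Why: SNAr of the chain-end phenoxide on the formyl-activated fluoride, which installs ring A.

**Step 8**
Reactants: 12 pentamer aldehyde
Product: 14 pentamer phenol, 4-(4-{4-[3,5-dimethoxy-4-(3,4,5-trimethoxyphenoxy)phenoxy]-3,5-dimethoxyphenoxy}-3,5-dimethoxyphenoxy)-3,5-dimethoxyphenol (undecamethyl ether of the target), via pentamer aryl formate 13 (not isolated)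
Conditions: mCPBA (1.5 equiv), CH2Cl2, 0 °C to rt; aq Na2S2O3/NaHCO3 wash; then K2CO3 (cat.), MeOH, rt
Reagents that add atoms: mCPBA, OOC(=O)c1cccc(Cl)c1
Why: Baeyer–Villiger (Dakin-type) oxidation with aryl migration, then formate methanolysis, which reveals the para OH of ring A.

**Step 9**
Reactants: 14 pentamer phenol
Product: 15 target CNP0308003.0 (all eleven OMe groups converted to OH)
Conditions: BBr3 (20 equiv), CH2Cl2, −78 °C to rt, Ar; then MeOH, H2O; Sephadex LH-20 or RP-HPLC under Ar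
Reagents that add atoms: none
Why: Lewis-acid-mediated SN2 demethylation of aryl methyl ethers, in which BBr3 cleaves the O–CH3 bonds but not the diaryl ether C–O bonds, and no stereocentre is involved.

## Compound list

1 | 3,4,5-trimethoxyphenol | COc1cc(O)cc(OC)c1OC | starting material
2 | 4-fluoro-3,5-dimethoxybenzaldehyde | COc1cc(C=O)cc(OC)c1F | starting material
3 | 3,5-dimethoxy-4-(3,4,5-trimethoxyphenoxy)benzaldehyde | COc1cc(Oc2c(OC)cc(C=O)cc2OC)cc(OC)c1OC | intermediate
4 | dimer aryl formate, 3,5-dimethoxy-4-(3,4,5-trimethoxyphenoxy)phenyl formate | COc1cc(Oc2c(OC)cc(OC=O)cc2OC)cc(OC)c1OC | intermediate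
5 | 3,5-dimethoxy-4-(3,4,5-trimethoxyphenoxy)phenol | COc1cc(Oc2c(OC)cc(O)cc2OC)cc(OC)c1OC | intermediate
6 | trimer aldehyde | COc1cc(Oc2c(OC)cc(Oc3c(OC)cc(C=O)cc3OC)cc2OC)cc(OC)c1OC | intermediate
7 | trimer aryl formate | COc1cc(Oc2c(OC)cc(Oc3c(OC)cc(OC=O)cc3OC)cc2OC)cc(OC)c1OC | intermediate
8 | trimer phenol | COc1cc(Oc2c(OC)cc(Oc3c(OC)cc(O)cc3OC)cc2OC)cc(OC)c1OC | intermediate
9 | tetramer aldehyde | COc1cc(Oc2c(OC)cc(Oc3c(OC)cc(Oc4c(OC)cc(C=O)cc4OC)cc3OC)cc2OC)cc(OC)c1OC | intermediate
10 | tetramer aryl formate | COc1cc(Oc2c(OC)cc(Oc3c(OC)cc(Oc4c(OC)cc(OC=O)cc4OC)cc3OC)cc2OC)cc(OC)c1OC | intermediate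
11 | tetramer phenol | COc1cc(Oc2c(OC)cc(Oc3c(OC)cc(Oc4c(OC)cc(O)cc4OC)cc3OC)cc2OC)cc(OC)c1OC | intermediate
12 | pentamer aldehyde | COc1cc(Oc2c(OC)cc(Oc3c(OC)cc(Oc4c(OC)cc(Oc5c(OC)cc(C=O)cc5OC)cc4OC)cc3OC)cc2OC)cc(OC)c1OC | intermediate
13 | pentamer aryl formate | COc1cc(Oc2c(OC)cc(Oc3c(OC)cc(Oc4c(OC)cc(Oc5c(OC)cc(OC=O)cc5OC)cc4OC)cc3OC)cc2OC)cc(OC)c1OC | intermediate
14 | pentamer phenol (undecamethyl ether of the target) | COc1cc(Oc2c(OC)cc(Oc3c(OC)cc(Oc4c(OC)cc(Oc5c(OC)cc(O)cc5OC)cc4OC)cc3OC)cc2OC)cc(OC)c1OC | intermediate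
15 | CNP0308003.0 | Oc1cc(O)c(Oc2cc(O)c(Oc3cc(O)c(Oc4cc(O)c(Oc5cc(O)c(O)c(O)c5)c(O)c4)c(O)c3)c(O)c2)c(O)c1 | target

## Summary

Total step count: 9. Longest linear sequence: 9.

**Three steps most likely to fail**

1. Step 1 (and its repeats, steps 3, 5 and 7): SNAr at a fluoride flanked by two electron-donating OMe groups may be slow. Fallback: change from SNAr to copper catalysis. Setting out from 1, an Ullmann-type coupling with commercial 4-bromo-3,5-dimethoxybenzaldehyde (CuI, N,N-dimethylglycine, Cs2CO3, dioxane, 100 °C) gives the same aldehyde and so returns to the route directly at 3. No new compound is made (F0).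

2. Step 2 (and its repeats, steps 4, 6 and 8): with the aldehyde, H-migration to the benzoic acid or peracid attack on the electron-rich rings can compete. Fallback: replace the formyl group by an acetyl group, where only the aryl group can migrate. Setting out from 3, MeMgBr (THF, 0 °C) gives the racemic secondary alcohol 1-[3,5-dimethoxy-4-(3,4,5-trimethoxyphenoxy)phenyl]ethanol F1. Dess–Martin oxidation gives the methyl ketone 1-[3,5-dimethoxy-4-(3,4,5-trimethoxyphenoxy)phenyl]ethanone F2. Baeyer–Villiger oxidation (mCPBA, NaHCO3, CH2Cl2) gives the aryl acetate 3,5-dimethoxy-4-(3,4,5-trimethoxyphenoxy)phenyl acetate F3. K2CO3/MeOH then returns to the route at 5.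

3. Step 9: eleven demethylations on one molecule risk partially methylated mixtures, and the free dodecaphenol is air-sensitive and hard to purify. Fallback: isolate through a peracetate. Setting out from 14, BBr3 demethylation is followed, without isolating the polyphenol, by Ac2O/pyridine to give the dodecaacetate of the target F4. F4 is stable and can be purified on silica, which removes under-demethylated material. Acid methanolysis (1.25 M HCl in MeOH, rt, Ar) and evaporation then return to the route at 15.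

## Further compounds

F0 | step 1 | none | none
F1 | step 2 | 1-[3,5-dimethoxy-4-(3,4,5-trimethoxyphenoxy)phenyl]ethanol (racemic) | COc1cc(Oc2c(OC)cc(C(C)O)cc2OC)cc(OC)c1OC
F2 | step 2 | 1-[3,5-dimethoxy-4-(3,4,5-trimethoxyphenoxy)phenyl]ethanone | COc1cc(Oc2c(OC)cc(C(C)=O)cc2OC)cc(OC)c1OC
F3 | step 2 | 3,5-dimethoxy-4-(3,4,5-trimethoxyphenoxy)phenyl acetate | COc1cc(Oc2c(OC)cc(OC(C)=O)cc2OC)cc(OC)c1OC
F4 | step 9 | dodecaacetate of the target | CC(=O)Oc1cc(OC(C)=O)c(Oc2cc(OC(C)=O)c(Oc3cc(OC(C)=O)c(Oc4cc(OC(C)=O)c(Oc5cc(OC(C)=O)c(OC(C)=O)c(OC(C)=O)c5)c(OC(C)=O)c4)c(OC(C)=O)c3)c(OC(C)=O)c2)c(OC(C)=O)c1
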